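Conventions: all bicyclic compounds carry drimane numbering (ring A = C1–C5 and C10, ring B = C5–C10, C11 = benzylic CH2). The "upper face" of ring B is the face that carries C11, the "lower face" the one that carries the 9-methyl group. Compound numbers are those of the steps and of the compound list.

## Analysis of the target

Target 25 is a 2-hydroxy-5-methoxy-1,4-benzoquinone tied through a methylene group (C11) to an octalin: ring A holds the C4 gem-dimethyl group, ring B the C5=C6 alkene, the secondary methyl at C8 and the quaternary C9, and C10 is the ring-fusion CH. Three contiguous stereocentres are present, 8S, 9R and 10S: the 8- and 9-methyl groups lie on one face of ring B together with C1, while H10 and C11 lie on the other. C4 and C5 carry no stereochemical information, so whatever configuration is created there on the way is of no consequence. The quinone is a vinylogous acid, an electrophile and an oxidant and must be unveiled last; the C5=C6 alkene sits next to the quaternary C4, and protonation at C6 would give a C5 cation that invites methyl migration or capture by the quinone hydroxyl, so strong acid is excluded at the end. The difficulties are the quaternary C9 with its neopentyl arylmethyl arm between two stereocentres, an alkene whose position cannot be trusted to an ordinary elimination, and an unsymmetrical oxygenation pattern on the quinone. The feature that is used is that C10 and C5, the atoms through which ring A is fused, are the β- and α-carbons of a carbonyl group at C6, that C8 is the β′-carbon of the same carbonyl, and that C9 lies between them: ring B is a 4-methyl-4-arylmethylcyclohexa-2,5-dienone in disguise. Such a dienone is achiral; one arm can take ring A by a [4+2] addition that breaks the symmetry, the other arm can take the 8-methyl group, and the carbonyl carbon itself ends as the alkene carbon C6.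

## Retrosynthetic reasoning

The C–O bonds of the quinone are traced back to aryl methyl ethers: 25 comes from dimethoxyquinone 24 by exchange of one methoxy group for hydroxyl, and 24 from tetramethoxyarene 23 by oxidative demethylation. The cut is made here because the arene survives organolithium, organocopper, acid, base and hydride chemistry and the quinone does not. Forward, either para pair of methoxy groups gives the same quinone (the ring has a mirror plane through the carbon bearing C11), and the hydrolysis must touch only the methoxy group beside the alkyl substituent, which is twisted out of conjugation and so the more ester-like.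

Ring A of 23 is then given back an oxygen at C2: 23 from ketone 21 by carbonyl-to-methylene reduction, 21 from dioxolane 20. C2 is where the diene of the key step leaves its oxygen. As a ketal it is silent during the organometallic steps, and as a ketone flanked by two methylene groups it is easy to remove.

The C5=C6 alkene and one C4 methyl group are disconnected together. 20 is the reduction product of enol triflate 19, and 19 arises when a methylcopper reagent adds to C4 of enone 17, whose C4=C5 alkene is conjugated with the C6 ketone, and enolate 18 is captured on oxygen. The obvious alternative, adding this methyl group to a ring A enone conjugated with C2, does not hold: with the C6 ketone in place that substrate is a vinylogous 1,3-diketone, far too acidic at C5 for an organocopper reagent. It would also leave the alkene to be made by enolising the C6 ketone towards C5, against the kinetic preference for C7. With C6 as the acceptor carbonyl the conjugate addition itself fixes the alkene position.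

17 is traced to 16 by two acid-driven changes in ring A: the silyl enol ether becomes the dioxolane, and methanol is lost from C4 towards C5. This works because the C4 methoxy group is β to C6 as well as to the masked C2 carbonyl. The C4 and C5 configurations vanish here.

The C8–CH3 bond of 16 is cut next, giving enone 15; the arm of the dienone that was not used in the cycloaddition is the acceptor. The forward addition must place methyl on the lower face, cis to the 9-methyl group.

15 is cut at C10–C1 and C5–C4 into dienone 11 and diene 14. This removes ring A, two skeletal bonds and all stereochemical information at once, and returns an achiral precursor, so the absolute configuration can come from a catalyst. The forward reaction must choose one of two enantiotopic enone arms and the face anti to the arylmethyl group. The diene keeps a methoxy group at its fully substituted terminus so that ring closure can also run stepwise through an oxocarbenium ion. Its silyl group is tert-butyldimethylsilyl, which is less prone than trimethylsilyl to pass to the counter-ion of the catalyst and lets the enol ether in 15 survive the next step.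

14 comes from enone 12 by kinetic enolisation at the acetyl methyl group and O-silylation (enolate 13).

11 is the dehydrogenation product of cyclohexenone 9 through dienol ether 10. 9 is assembled by annulation of aldehyde 6 with enone 7 through keto aldehyde 8. 6 comes from enal 5 by saturation of the alkene, 5 from aldehydes 3 and 4 by condensation, and 3 from arene 1 through aryllithium 2. The stereocentre of 6 becomes the prochiral quaternary carbon of 11, so nothing before the key step needs stereocontrol.

## Alternatives that were turned down

Alternative 1: Both ring B bonds C5–C10 and C8–C9 are cut, with the C1–C4 tether closing ring A in the same event and a formyl group standing in for the arylmethyl arm. Forward, triene A1, an (E)-2-methylenal tethered to a 2-silyloxydiene, is activated at the aldehyde by a protonated chiral oxazaborolidine and cyclises to the cis-fused octalin aldehyde A2. In its favour, two rings and C8, C9 and C10 arise in one suprafacial event. On C8 it is stronger than the chosen route, which sets that centre by a substrate-controlled cuprate addition. Against it: A1 is a linear chain with three geometry-defined alkenes, one a silyl enol ether on a diene terminus next to the quaternary C4, and needs many steps. The enol ether of A2 is C6=C7, so the C5=C6 alkene is still unsolved. The arene must later be joined to a neopentyl aldehyde and the benzylic oxygen removed. The chosen route reaches its symmetric precursor in five steps, carries the arene from the start and uses the C6 carbonyl to place the alkene.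

Alternative 2: The C9–C10 bond is cut through a [3,3] shift that also breaks O–C6. Forward, the silyl ketene acetal of δ-lactone A3 (enolate formation, O-silylation, heat) rearranges across the ring A alkene and contracts to acid A4, closing ring B. In its favour, the ring-constrained transition state relays configuration from C6 and C8 to C9 and C10, and the C5=C6 alkene appears in place directly. On alkene placement it is stronger than the chosen route, which needs a triflation and a reduction. Against it: A4 carries a carboxyl group where the 9-methyl group is needed, and reducing a fully substituted neopentyl carboxyl to methyl costs three or more steps. A3 needs two stereocentres set beforehand and a fully substituted ketene acetal at a crowded α-carbon. The chosen route takes its absolute configuration from one catalytic step on an achiral substrate and has the 9-methyl group from the start.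

Alternative 3: The quinone ring itself is cut, between the carbonyl carbon and the methoxy-bearing carbon. Forward, cyclobutenone A5 opens near 140 °C to a vinylketene that closes onto the methoxyalkyne and gives the tert-butyl ether A6, which mild acid would turn into 25. In its favour, all four quinone substituents are placed by connectivity, so no selective hydrolysis is needed; on that point it is stronger than the chosen route. Against it: it leaves the octalin with its three stereocentres untouched as a problem, and it needs a neopentyl organometallic derived from that octalin to be joined to a four-membered ring. The alkoxyalkynyl anion is delicate, and ring closure can divert to a five-membered ring. The chosen route masks the quinone as an arene from step 1 and unveils it in two known operations.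

Key step: step 7

Assumption: the sense of induction in step 7 is taken from the α-C–H···O binding model of protonated oxazaborolidines with cyclic enones, which calls for the catalyst derived from (S)-α,α-diphenylprolinol; the (R)-catalyst would give the mirror-image series.

## Route

Step 1
Reactants: 1 1,2,4,5-tetramethoxybenzene
Product: 3 2,3,5,6-tetramethoxybenzaldehyde, via aryllithium 2 (not isolated)
Conditions: n-BuLi, THF, 0 → 23 °C; DMF, 0 °C; aq. NH4Cl
Reagents that add atoms: N,N-dimethylformamide, CN(C)C=O
Why: Directed ortho-lithiation at the ring hydrogen flanked by two methoxy groups, then formylation of the aryllithium.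

Step 2
Reactants: 3 2,3,5,6-tetramethoxybenzaldehyde, 4 propanal
Product: 5 (2E)-2-methyl-3-(2,3,5,6-tetramethoxyphenyl)prop-2-enal
Conditions: NaOH (aq., cat.), MeOH, slow addition of 4, 23 → 50 °C
Reagents that add atoms: none
Why: Crossed aldol condensation (Claisen–Schmidt type) of a non-enolisable aryl aldehyde with propanal, the way 2-methylcinnamaldehydes are made; dehydration gives the E enal.

Step 3
Reactants: 5 (2E)-2-methyl-3-(2,3,5,6-tetramethoxyphenyl)prop-2-enal
Product: 6 2-methyl-3-(2,3,5,6-tetramethoxyphenyl)propanal (racemic)
Conditions: H2 (1 atm), Pd/C, EtOAc, 23 °C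
Reagents that add atoms: none
Why: Chemoselective hydrogenation of the conjugated alkene over palladium; the new α-stereocentre need not be controlled because it becomes the prochiral carbon of 11.

Step 4
Reactants: 6 2-methyl-3-(2,3,5,6-tetramethoxyphenyl)propanal, 7 methyl vinyl ketone
Product: 9 4-methyl-4-[(2,3,5,6-tetramethoxyphenyl)methyl]cyclohex-2-en-1-one (racemic), via keto aldehyde 8 (not isolated)
Conditions: KOH (cat.), EtOH, 0 → 23 °C, then 60 °C
Reagents that add atoms: none
Why: Robinson annulation: Michael addition of the α-branched aldehyde enolate to 7, then aldol condensation of the methyl ketone onto the aldehyde, as used for other 4,4-disubstituted cyclohexenones.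

Step 5
Reactants: 9 4-methyl-4-[(2,3,5,6-tetramethoxyphenyl)methyl]cyclohex-2-en-1-one
Product: 11 4-methyl-4-[(2,3,5,6-tetramethoxyphenyl)methyl]cyclohexa-2,5-dien-1-one, via trimethylsilyl dienol ether 10 (not isolated)
Conditions: LiN(i-Pr)2, THF, −78 °C; Me3SiCl; then Pd(OAc)2 (1.1 equiv), MeCN, 23 °C
Reagents that add atoms: none
Why: Saegusa–Ito dehydrogenation: kinetic α′-deprotonation gives the cross-conjugated dienol ether, which divalent palladium converts into the dienone; this avoids quinone oxidants that would attack the electron-rich arene.

Step 6
Reactants: 12 (3E)-4-methoxypent-3-en-2-one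
Product: 14 tert-butyl{[(3E)-4-methoxypenta-1,3-dien-2-yl]oxy}dimethylsilane, via lithium enolate 13 (not isolated)
Conditions: LiN(i-Pr)2, THF, −78 °C; t-BuMe2SiCl, DMPU, −78 → 0 °C
Reagents that add atoms: tert-butyldimethylsilyl chloride, CC(C)(C)[Si](C)(C)Cl
Why: Kinetic deprotonation at the acetyl methyl group and O-silylation give the 2-silyloxydiene with the E enol ether geometry kept.

Step 7
Reactants: 11 4-methyl-4-[(2,3,5,6-tetramethoxyphenyl)methyl]cyclohexa-2,5-dien-1-one, 14 tert-butyl{[(3E)-4-methoxypenta-1,3-dien-2-yl]oxy}dimethylsilane
Product: 15 (4R,4aR,8S,8aR)-6-[(tert-butyldimethylsilyl)oxy]-8-methoxy-4,8-dimethyl-4-[(2,3,5,6-tetramethoxyphenyl)methyl]-4a,5,8,8a-tetrahydronaphthalen-1(4H)-one (cis-fused; C6 ketone, C7=C8 enone, ring A silyl enol ether C2=C3, C4 methoxy)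
Conditions: (S)-1-(2-methylphenyl)-3,3-diphenyltetrahydro-1H,3H-pyrrolo[1,2-c][1,3,2]oxazaborole (20 mol %), HNTf2 (18 mol %), CH2Cl2, −78 → −40 °C; then Et3N
Reagents that add atoms: none
Why: The N-protonated oxazaborolidine binds the carbonyl oxygen of 11 at boron with the α-C–H of one arm held by the ring oxygen, and the CH2 terminus of 14, made nucleophilic by the 2-silyloxy and 4-methoxy groups, bonds to the β-carbon C10 while the methoxy-bearing terminus bonds to the α-carbon C5, either in one strongly asynchronous step or as a Mukaiyama–Michael addition followed by collapse of the boron enolate onto the methoxycarbenium ion. The closest known reaction type is the protonated-oxazaborolidine-catalysed Diels–Alder reaction of cyclic enones, quinones and quinone-monoketal-type dienones with 2-silyloxydienes. Ring A closes as a six-membered ring, suprafacially on both partners in the concerted picture and as a 6-(enolexo)-exo-trig closure in the stepwise limit. C9 becomes stereogenic because only one of the two enantiotopic arms reacts, and the catalyst chooses that arm. C10 is set by the face of attack, anti to the arylmethyl group, which puts C1 cis to the 9-methyl group and H10 cis to C11. C5 follows from suprafacial addition (cis ring fusion) and C4 from the endo orientation and the E geometry of 14; both are erased in step 9, so epimers at these centres converge. Regiochemistry is fixed by the polarity of the diene. The step needs arm and face selection together: the catalyst permits either the wanted arm from the lower face or the other arm from the upper face, the arylmethyl group disfavours the second, and the mirror-image product would need the combination that the catalyst rejects.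

Step 8
Reactants: 15 cis-fused cycloadduct
Product: 16 (3S,4R,4aR,8S,8aR)-6-[(tert-butyldimethylsilyl)oxy]-8-methoxy-3,4,8-trimethyl-4-[(2,3,5,6-tetramethoxyphenyl)methyl]-3,4,4a,5,8,8a-hexahydronaphthalen-1(2H)-one (8-methyl on the lower face, cis to 9-methyl)
Conditions: Me2CuLi (from CuI, MeLi), Et2O, −78 → −30 °C; aq. NH4Cl
Reagents that add atoms: lithium dimethylcuprate, [Li+].C[Cu-]C
Why: Cuprate conjugate addition to the remaining enone arm; ring B of 15 should rest in the half-chair that keeps C4 equatorial (the other would set C4 and the 9-methyl group syn-axial), which holds the arylmethyl group pseudoaxial on the upper face next to C8, so methyl should enter from the lower face. The enolate formed is the C6–C7 one, so the β-methoxy group and the silyl enol ether are not touched.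

Step 9
Reactants: 16 8-methyl ketone
Product: 17 (7'S,8'R,8a'S)-4',7',8'-trimethyl-8'-[(2,3,5,6-tetramethoxyphenyl)methyl]-6',7',8',8a'-tetrahydro-1'H-spiro[[1,3]dioxolane-2,2'-naphthalen]-5'(3'H)-one (C2 dioxolane, C4=C5 alkene conjugated with the C6 ketone)
Conditions: HOCH2CH2OH, TsOH·H2O (cat.), benzene, reflux, water separator
Reagents that add atoms: ethylene glycol, OCCO
Why: Acid turns the silyl enol ether into the C2 dioxolane and expels methanol from C4, which is β to the C6 ketone, giving the conjugated tetrasubstituted enone. Under equilibrating conditions the hindered conjugated C6 ketone stays free, as in selective ketalisation of ene-diones; C10 is not enolisable in this enone and keeps its configuration.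

Step 10
Reactants: 17 dioxolane enone
Product: 19 (7'S,8'R,8a'S)-4',4',7',8'-tetramethyl-8'-[(2,3,5,6-tetramethoxyphenyl)methyl]-3',4',6',7',8',8a'-hexahydro-1'H-spiro[[1,3]dioxolane-2,2'-naphthalen]-5'-yl trifluoromethanesulfonate, via lithium enolate 18 (not isolated)
Conditions: Me2CuLi (from CuI, MeLi; 3 equiv), Et2O, −20 → 0 °C; then PhNTf2, THF, 0 → 23 °C; aq. NH4Cl
Reagents that add atoms: lithium dimethylcuprate, [Li+].C[Cu-]C; N-phenylbis(trifluoromethanesulfonimide), O=S(=O)(N(c1ccccc1)S(=O)(=O)C(F)(F)F)C(F)(F)F
Why: Conjugate addition to an s-cis alkylidene ketone of the pulegone type makes the C4 gem-dimethyl group (no stereocentre) and leaves the enolate only as C5=C6; O-sulfonylation in the same flask fixes that alkene position.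

Step 11
Reactants: 19 enol triflate
Product: 20 (7'S,8'R,8a'S)-4',4',7',8'-tetramethyl-8'-[(2,3,5,6-tetramethoxyphenyl)methyl]-3',4',6',7',8',8a'-hexahydro-1'H-spiro[[1,3]dioxolane-2,2'-naphthalene]
Conditions: Pd(OAc)2 (5 mol %), PPh3, Bu3N, HCO2H, DMF, 60 °C
Reagents that add atoms: none
Why: Palladium-catalysed formate reduction of an enol triflate: oxidative addition to zerovalent palladium, formate exchange, loss of CO2 and reductive elimination put hydrogen on C6 without moving the alkene.

Step 12
Reactants: 20 alkene dioxolane
Product: 21 (7S,8R,8aS)-4,4,7,8-tetramethyl-8-[(2,3,5,6-tetramethoxyphenyl)methyl]-3,4,6,7,8,8a-hexahydronaphthalen-2(1H)-one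
Conditions: 1 M HCl, THF, 23 °C
Reagents that add atoms: water, O
Why: Acetal hydrolysis under conditions too mild to protonate the trisubstituted alkene; the C2 ketone is γ,δ to the alkene and cannot conjugate with it.

Step 13
Reactants: 21 C2 ketone
Product: 23 3-{[(1R,2S,8aS)-1,2,5,5-tetramethyl-1,2,3,5,6,7,8,8a-octahydronaphthalen-1-yl]methyl}-1,2,4,5-tetramethoxybenzene, via hydrazone 22 (not isolated)
Conditions: N2H4·H2O, KOH, diethylene glycol, 130 °C, then 200 °C
Reagents that add atoms: none
Why: Wolff–Kishner reduction of an unhindered cyclohexanone flanked by two methylene groups; the isolated alkene and the aryl ethers carry no function that base can engage, and no stereocentre is α to the carbonyl.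

Step 14
Reactants: 23 tetramethoxyarene
Product: 24 2,5-dimethoxy-3-{[(1R,2S,8aS)-1,2,5,5-tetramethyl-1,2,3,5,6,7,8,8a-octahydronaphthalen-1-yl]methyl}cyclohexa-2,5-diene-1,4-dione
Conditions: (NH4)2Ce(NO3)6, MeCN/H2O, 0 °C
Reagents that add atoms: water, O
Why: Oxidative demethylation of a para-dimethoxyarene by tetravalent cerium through the arene radical cation, with water supplying the carbonyl oxygens; both para pairs lead to the same quinone, and the isolated alkene is not oxidised under these conditions.

Step 15
Reactants: 24 dimethoxyquinone
Product: 25 2-hydroxy-5-methoxy-3-{[(1R,2S,8aS)-1,2,5,5-tetramethyl-1,2,3,5,6,7,8,8a-octahydronaphthalen-1-yl]methyl}cyclohexa-2,5-diene-1,4-dione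
Conditions: KOH, MeOH/H2O, 23 → 50 °C; then 1 M HCl, 0 °C
Reagents that add atoms: potassium hydroxide, [K+].[OH-]
Why: Addition–elimination of hydroxide on a vinylogous ester; the methoxy group beside the alkyl substituent is forced out of the ring plane, conjugates less and should be displaced in preference to the one beside the ring hydrogen. The product is protected as its vinylogous carboxylate until the cold acid quench.

## Compound list

1 | 1,2,4,5-tetramethoxybenzene | COc1cc(OC)c(OC)cc1OC | starting material
2 | (2,3,5,6-tetramethoxyphenyl)lithium | COc1cc(OC)c(OC)c([Li])c1OC | intermediate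
3 | 2,3,5,6-tetramethoxybenzaldehyde | COc1cc(OC)c(OC)c(C=O)c1OC | intermediate
4 | propanal | CCC=O | starting material
5 | (2E)-2-methyl-3-(2,3,5,6-tetramethoxyphenyl)prop-2-enal | COc1cc(OC)c(OC)c(/C=C(\C)C=O)c1OC | intermediate
6 | 2-methyl-3-(2,3,5,6-tetramethoxyphenyl)propanal (racemic) | COc1cc(OC)c(OC)c(CC(C)C=O)c1OC | intermediate
7 | methyl vinyl ketone (but-3-en-2-one) | C=CC(C)=O | starting material
8 | 2-methyl-5-oxo-2-[(2,3,5,6-tetramethoxyphenyl)methyl]hexanal (racemic) | COc1cc(OC)c(OC)c(CC(C)(C=O)CCC(C)=O)c1OC | intermediate
9 | 4-methyl-4-[(2,3,5,6-tetramethoxyphenyl)methyl]cyclohex-2-en-1-one (racemic) | COc1cc(OC)c(OC)c(CC2(C)CCC(=O)C=C2)c1OC | intermediate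
10 | trimethyl({5-methyl-5-[(2,3,5,6-tetramethoxyphenyl)methyl]cyclohexa-1,3-dien-2-yl}oxy)silane (racemic) | COc1cc(OC)c(OC)c(CC2(C)CC=C(O[Si](C)(C)C)C=C2)c1OC | intermediate
11 | 4-methyl-4-[(2,3,5,6-tetramethoxyphenyl)methyl]cyclohexa-2,5-dien-1-one (achiral) | COc1cc(OC)c(OC)c(CC2(C)C=CC(=O)C=C2)c1OC | intermediate
12 | (3E)-4-methoxypent-3-en-2-one | CO/C(C)=C/C(C)=O | starting material
13 | lithium (3E)-4-methoxypenta-1,3-dien-2-olate | C=C(O[Li])/C=C(\C)OC | intermediate
14 | tert-butyl{[(3E)-4-methoxypenta-1,3-dien-2-yl]oxy}dimethylsilane | C=C(O[Si](C)(C)C(C)(C)C)/C=C(\C)OC | intermediate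
15 | (4R,4aR,8S,8aR)-6-[(tert-butyldimethylsilyl)oxy]-8-methoxy-4,8-dimethyl-4-[(2,3,5,6-tetramethoxyphenyl)methyl]-4a,5,8,8a-tetrahydronaphthalen-1(4H)-one | COc1cc(OC)c(OC)c(C[C@@]2(C)[C@@H]3CC(O[Si](C)(C)C(C)(C)C)=C[C@](C)(OC)[C@@H]3C(=O)C=C2)c1OC | intermediate
16 | (3S,4R,4aR,8S,8aR)-6-[(tert-butyldimethylsilyl)oxy]-8-methoxy-3,4,8-trimethyl-4-[(2,3,5,6-tetramethoxyphenyl)methyl]-3,4,4a,5,8,8a-hexahydronaphthalen-1(2H)-one | COc1cc(OC)c(OC)c(C[C@@]2(C)[C@@H]3CC(O[Si](C)(C)C(C)(C)C)=C[C@](C)(OC)[C@@H]3C(=O)C[C@@H]2C)c1OC | intermediate
17 | (7'S,8'R,8a'S)-4',7',8'-trimethyl-8'-[(2,3,5,6-tetramethoxyphenyl)methyl]-6',7',8',8a'-tetrahydro-1'H-spiro[[1,3]dioxolane-2,2'-naphthalen]-5'(3'H)-one | COc1cc(OC)c(OC)c(C[C@@]2(C)[C@@H]3CC4(OCCO4)CC(C)=C3C(=O)C[C@@H]2C)c1OC | intermediate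
18 | lithium C5=C6 enolate of the 4,4-dimethyl ketone (dioxolane at C2) | COc1cc(OC)c(OC)c(C[C@@]2(C)[C@@H]3CC4(OCCO4)CC(C)(C)C3=C(O[Li])C[C@@H]2C)c1OC | intermediate
19 | (7'S,8'R,8a'S)-4',4',7',8'-tetramethyl-8'-[(2,3,5,6-tetramethoxyphenyl)methyl]-3',4',6',7',8',8a'-hexahydro-1'H-spiro[[1,3]dioxolane-2,2'-naphthalen]-5'-yl trifluoromethanesulfonate | COc1cc(OC)c(OC)c(C[C@@]2(C)[C@@H]3CC4(OCCO4)CC(C)(C)C3=C(OS(=O)(=O)C(F)(F)F)C[C@@H]2C)c1OC | intermediate
20 | (7'S,8'R,8a'S)-4',4',7',8'-tetramethyl-8'-[(2,3,5,6-tetramethoxyphenyl)methyl]-3',4',6',7',8',8a'-hexahydro-1'H-spiro[[1,3]dioxolane-2,2'-naphthalene] | COc1cc(OC)c(OC)c(C[C@@]2(C)[C@@H]3CC4(OCCO4)CC(C)(C)C3=CC[C@@H]2C)c1OC | intermediate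
21 | (7S,8R,8aS)-4,4,7,8-tetramethyl-8-[(2,3,5,6-tetramethoxyphenyl)methyl]-3,4,6,7,8,8a-hexahydronaphthalen-2(1H)-one | COc1cc(OC)c(OC)c(C[C@@]2(C)[C@@H]3CC(=O)CC(C)(C)C3=CC[C@@H]2C)c1OC | intermediate
22 | hydrazone of ketone 21 | COc1cc(OC)c(OC)c(C[C@@]2(C)[C@@H]3CC(=NN)CC(C)(C)C3=CC[C@@H]2C)c1OC | intermediate
23 | 3-{[(1R,2S,8aS)-1,2,5,5-tetramethyl-1,2,3,5,6,7,8,8a-octahydronaphthalen-1-yl]methyl}-1,2,4,5-tetramethoxybenzene | COc1cc(OC)c(OC)c(C[C@@]2(C)[C@@H]3CCCC(C)(C)C3=CC[C@@H]2C)c1OC | intermediate
24 | 2,5-dimethoxy-3-{[(1R,2S,8aS)-1,2,5,5-tetramethyl-1,2,3,5,6,7,8,8a-octahydronaphthalen-1-yl]methyl}cyclohexa-2,5-diene-1,4-dione | COC1=CC(=O)C(OC)=C(C[C@@]2(C)[C@@H]3CCCC(C)(C)C3=CC[C@@H]2C)C1=O | intermediate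
25 | 2-hydroxy-5-methoxy-3-{[(1R,2S,8aS)-1,2,5,5-tetramethyl-1,2,3,5,6,7,8,8a-octahydronaphthalen-1-yl]methyl}cyclohexa-2,5-diene-1,4-dione | COC1=CC(=O)C(O)=C(C[C@@]2(C)[C@@H]3CCCC(C)(C)C3=CC[C@@H]2C)C1=O | target

## Step count and least certain steps

Total: 15 steps. Longest linear sequence: 14 steps (steps 1–5 and 7–15); step 6 is a one-step branch.

Step 7 (key step). Three processes may interfere. Ring closure may fail after the first C–C bond, because the fully substituted methoxy-bearing terminus must bond to C5 and the first bond forms at the neopentyl-type C10. The acid may trigger a dienone–phenol rearrangement of 11 by 1,2-shift of the electron-rich arylmethyl group. Discrimination of arm or face may be weak.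

Step 8. Facial selectivity may be poor or reversed: the axial C1 methylene of ring A is 1,3-related to C8 on the lower face and may outweigh the arylmethyl group on the upper face. Fallback: let hydrogen, not methyl, be delivered to C8 in the stereodefining step. From 15, Me2CuLi with Me3SiCl trapping gives the bis(silyl enol ether) F1 (C8 configuration immaterial). Pd(OAc)2 in MeCN dehydrogenates the trimethylsilyl enol ether selectively (the ring A enol ether has no hydrogen on C4 and transmetalates slowly) to the 8-methyl-7-en-6-one F2. Conjugate reduction with [(Ph3P)CuH]6 then brings hydride to C8 from the face that methyl had preferred and leaves the 8-methyl group on the lower face. This sets out from 15 and comes back at 16.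

Step 10. Addition to the fully substituted β-carbon C4 may be slow, with competing enolisation at C7 or 1,2-addition, and O-sulfonylation of the hindered tetrasubstituted enolate may be incomplete. Fallback: make the same two changes by allylic substitution. 1,2-Reduction of 17 (NaBH4, CeCl3·7H2O, MeOH) gives the allylic alcohol F3, esterification with picolinic acid (carbodiimide, DMAP) gives the picolinate F4, and MeMgBr with CuBr·SMe2 delivers methyl to C4 in an anti-SN2′ substitution that shifts the alkene to C5=C6. This sets out from 17 and comes back at 20, so that 19 is bypassed.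

Step 15. Regioselectivity may be lost through attack at the methoxy group beside the ring hydrogen, or the quinone may degrade in base. Fallback: hydrolyse both vinylogous esters of 24 (NaOH, aqueous dioxane, then cold dilute acid) to the 2,5-dihydroxyquinone F5 and methylate its unhindered hydroxyl, the one beside the ring hydrogen, with one equivalent of Me3SiCHN2 in MeOH/toluene at 0 °C. This sets out from 24 and comes back at 25.

## Further compounds

F1 | step 8 | bis(silyl enol ether) of 16 (6-trimethylsilyloxy, C6=C7; C8 epimers) | COc1cc(OC)c(OC)c(C[C@@]2(C)[C@@H]3CC(O[Si](C)(C)C(C)(C)C)=C[C@](C)(OC)[C@@H]3C(O[Si](C)(C)C)=CC2C)c1OC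
F2 | step 8 | 8-methyl-7-en-6-one derived from 15 | COc1cc(OC)c(OC)c(C[C@@]2(C)[C@@H]3CC(O[Si](C)(C)C(C)(C)C)=C[C@](C)(OC)[C@@H]3C(=O)C=C2C)c1OC
F3 | step 10 | allylic alcohol from 17 (C6 hydroxyl, C4=C5 alkene; C6 configuration not controlled) | COc1cc(OC)c(OC)c(C[C@@]2(C)[C@@H]3CC4(OCCO4)CC(C)=C3C(O)C[C@@H]2C)c1OC
F4 | step 10 | pyridine-2-carboxylate (picolinate) of F3 | COc1cc(OC)c(OC)c(C[C@@]2(C)[C@@H]3CC4(OCCO4)CC(C)=C3C(OC(=O)c5ccccn5)C[C@@H]2C)c1OC
F5 | step 15 | 2,5-dihydroxy-3-{[(1R,2S,8aS)-1,2,5,5-tetramethyl-1,2,3,5,6,7,8,8a-octahydronaphthalen-1-yl]methyl}cyclohexa-2,5-diene-1,4-dione | OC1=CC(=O)C(O)=C(C[C@@]2(C)[C@@H]3CCCC(C)(C)C3=CC[C@@H]2C)C1=O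
A1 | alternative 1 | (2E,8Z,10E)-9-[(tert-butyldimethylsilyl)oxy]-2,7,7-trimethyldodeca-2,8,10-trienal | O=C/C(C)=C/CCCC(C)(C)/C=C(O[Si](C)(C)C(C)(C)C)/C=C/C
A2 | alternative 1 | cis-fused octalin aldehyde (formyl at C9, C6=C7 silyl enol ether, 8-methyl cis to 9-methyl) | O=C[C@@]1(C)[C@@H]2CCCC(C)(C)[C@@H]2C(O[Si](C)(C)C(C)(C)C)=C[C@@H]1C
A3 | alternative 2 | 4,6-trans-6-(6,6-dimethylcyclohex-1-en-1-yl)-4-methyl-3-[(2,3,5,6-tetramethoxyphenyl)methyl]oxan-2-one | O=C1O[C@@H](C2=CCCCC2(C)C)C[C@H](C)C1Cc1c(OC)c(OC)cc(OC)c1OC
A4 | alternative 2 | octalin carboxylic acid (carboxyl in place of the 9-methyl group) | COc1cc(OC)c(OC)c(C[C@@]2(C(=O)O)[C@@H]3CCCC(C)(C)C3=CC[C@@H]2C)c1OC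
A5 | alternative 3 | 3-tert-butoxy-4-hydroxy-4-(methoxyethynyl)-2-{[(1R,2S,8aS)-1,2,5,5-tetramethyl-1,2,3,5,6,7,8,8a-octahydronaphthalen-1-yl]methyl}cyclobut-2-en-1-one | COC#CC1(O)C(OC(C)(C)C)=C(C[C@@]2(C)[C@@H]3CCCC(C)(C)C3=CC[C@@H]2C)C1=O
A6 | alternative 3 | O-tert-butyl ether of 25 | COC1=CC(=O)C(OC(C)(C)C)=C(C[C@@]2(C)[C@@H]3CCCC(C)(C)C3=CC[C@@H]2C)C1=O
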